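Assumption: the SMILES is read as (R) at all three stereocentres, namely C2 of the oxolanone (ring A), the exocyclic carbon C1′ and C2 of the hydroxysuccinyl unit, which is therefore an (R)-malic acid 1-ester.

## Structural features

The target holds one ring, a 5-oxooxolane (ring A: O1, C2, C3, C4, C5=O), and one long chain. C2 of ring A is fully substituted: it carries O1, C3, a free carboxyl group and the exocyclic carbon C1′. C1′ is a tertiary stereocentre with a second free carboxyl group and a decamethylene tether. C2 and C1′ are directly bonded and both (R); this congested pair, an oxygenated quaternary carbon next to a tertiary one with three carboxyl carbons within four atoms, is the real difficulty. The tether ends in a primary oxygen acylated by C1 of (R)-malic acid, whose secondary hydroxyl and C4 carboxyl stay free; this third stereocentre lies thirteen bonds from the others, cannot be relayed from them and is best bought. Fragile points are the α-hydroxy ester of the malate (hydrolysis, acyl migration, β-elimination under base), the lactone (saponification) and C1′–H, which is α to a carboxyl and β to the lactone oxygen (E1cB opening). The last steps must therefore avoid base and hydrolysis. The key step exploits the fact that C2 bears both ring oxygen O1 and a carboxyl group while C1′ bears a one-carbon acid: with the C1′ carboxyl read as an alkene and C5=O read as the CH2 of an oxolane, C2–C1′ is the new bond of a 2-alkoxypent-4-enoic acid, the product of an ester-enolate [3,3] rearrangement in which O1 itself is the chelating α-alkoxy group.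

## Logic of the disconnections

22 ⇒ 21. The two benzyl C–O bonds of the esters on C2 and C1′ are the last bonds to be broken. Hydrogenolysis is neutral and non-hydrolytic, so the malate ester and the lactone of 22 survive. The demand is that 21 holds nothing else that is reducible or benzylic.

21 ⇒ 17 + 19 (19 from 18). The acyl C–O bond between the tether oxygen and C1 of the hydroxysuccinyl unit is cut. Opening the cyclic anhydride 19 at the carbonyl next to its acyloxy-bearing carbon gives the 1-ester and frees the C4 acid, so no protecting group is spent on that unit and the third stereocentre comes from purchased 18. The forward step needs regioselective attack, no base, and mild loss of the trifluoroacetyl group (via 20).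

17 ⇒ 16 ⇒ 15. The O–Si bond at the tether end and the two benzyl ester C–O bonds are protecting-group changes. They make the tether oxygen the only nucleophile in 17 and keep the intermediates chromatographable. Both forward steps must be mild enough not to enolise C1′ or open the lactone.

15 ⇒ 13 (via 14). No C–C bond is cut. The C5=O of ring A is traced back to a ring CH2 and the C1′ carboxyl to a propenyl group. This turns the lactone diacid into a mono-acid with one alkene and one cyclic ether, which is exactly a rearrangement product, and one oxidant performs both changes. The forward step must attack only the alkene and the C5–H bonds and spare the silyl ether.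

13 ⇒ 9 (key). The C2–C1′ bond is cut and the carboxyl oxygen is reconnected to the allylic carbon with transposition of the alkene. Both contiguous stereocentres and the most hindered bond are thereby traced back to an ester whose only lasting stereocentre is a secondary carbinol. The forward step needs one ketene acetal geometry, a chair transition state and complete 1,3-transfer of chirality.

9 ⇒ 7 + 8. The ester C–O bond is cut. 8 can be racemic because its stereocentre becomes planar on enolisation.

7 ⇒ 5 ⇒ 2 + 3 (2 from 1). The E-alkene of 7 is traced to the alkyne of 5, and the C(sp)–C(sp3) bond between C4 and C5 of 5 is cut to give 3, which carries the purchased carbinol centre, and bromide 2. The forward steps need C-alkylation of a dianion and a strictly trans-selective reduction.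

## Other disconnections considered

Alternative 1: the first that comes to mind. Cut C2–C1′ as an aldol bond: the titanium or boron enolate of the N-acyl oxazolidinone A1 (as the single enantiomer that delivers the required C2 and C1′ configurations) adds to the ketone of dibenzyl 2-oxopentanedioate A2 to give the tertiary aldol A3, which lactonises after removal of the auxiliary. Grounds for setting it aside:
- The ketone of A2 is flanked by two ester-bearing arms of similar size, so its faces are told apart only by chelation of the 1,2-dicarbonyl and not by a steric bias.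
- Tertiary aldolates are prone to retro-aldol cleavage, so the outcome may reflect equilibration.
- The auxiliary must be removed from an acyl group next to a quaternary carbinol.
- A1 itself needs about three steps from 2.

The chosen rearrangement forms the same bond intramolecularly and irreversibly, with both stereochemical inputs stored in an isolable precursor.

Alternative 2: cut the same bond as a vinylogous Mukaiyama–Michael addition. Silyloxyfuran A4 adds through C5 to the iminium ion of enal A5 (chiral secondary amine salt as catalyst) to give butenolide aldehyde A6 with both stereocentres; a Wittig reaction with an ω-oxygenated C9 ylide and hydrogenation would complete the chain. It is short and unconventional. Grounds for setting it aside: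
- The syn/anti sense comes from an open transition state that depends on co-catalyst and solvent, so the (R,R) pair is not secured by structure.
- A6 holds only two of the eleven chain carbons, so the chain is built after the stereo-defining step by a basic olefination next to a centre that can lose the furanone by retro-Michael reaction.
- Three carboxyl groups and the tether oxygen need separate protection, so the step count is not lower.

Alternative 3: cut C2–C1′ together with the acyl C–O bond of the C1′ carboxyl. A [2+2] cycloaddition of alkylketene A7 with the ketone of A2 under a chiral nucleophilic catalyst would give β-lactone A8, and acyl transfer from the four- to the five-membered lactone would give the core. Grounds for setting it aside: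
- Monoalkylketenes dimerise under nucleophilic catalysis faster than they add to a moderately electrophilic, enolisable ketone.
- The asymmetric variants known rely on aldehydes or strongly activated ketones, so the key step would rest on a reaction type not shown for this substrate class.
- Facial discrimination of A2 has the same weakness as in Alternative 1.
- β-Lactones of tertiary alcohols tend to ionise or lose CO2, which endangers C2 during the relay.

Key step: step 5

## Route

Step 1
Reactants: 1 10-bromodecan-1-ol
Product: 2 [(10-bromodecyl)oxy]tri(propan-2-yl)silane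
Conditions: i-Pr3SiCl, imidazole, CH2Cl2, 0 °C → rt
Reagents that add atoms: chlorotri(propan-2-yl)silane, CC(C)[Si](Cl)(C(C)C)C(C)C
Why: Silylation of a primary alcohol; the triisopropylsilyl ether has no aromatic ring, withstands organolithium bases, hydride and RuO4, and is later removed with fluoride without touching esters.

Step 2
Reactants: 3 (2R)-but-3-yn-2-ol; 2 [(10-bromodecyl)oxy]tri(propan-2-yl)silane
Product: 5 (2R)-14-{[tri(propan-2-yl)silyl]oxy}tetradec-3-yn-2-ol, via dilithium alkynolate 4 (not isolated)
Conditions: n-BuLi (2 equiv per 3), THF, −78 → 0 °C; then 2, DMPU, 0 °C → rt; H2O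
Reagents that add atoms: none
Why: Alkylation of a lithium acetylide with a primary bromide (SN2); in dianion 4 the acetylide carbon is far more nucleophilic than the lithium alkoxide, and the purchased (R)-carbinol centre is not touched.

Step 3
Reactants: 5 (2R)-14-{[tri(propan-2-yl)silyl]oxy}tetradec-3-yn-2-ol
Product: 7 (2R,3E)-14-{[tri(propan-2-yl)silyl]oxy}tetradec-3-en-2-ol, via cyclic vinylalanate 6 (not isolated)
Conditions: NaAlH2(OCH2CH2OCH3)2, THF, 0 °C → rt; aq. KNaC4H4O6
Reagents that add atoms: none
Why: Alkoxide-directed trans-hydroalumination of a propargylic alcohol: aluminium bound to the alkoxide ends on C4 in the five-membered alanate 6 while hydride adds to C3 from the opposite side, so protonolysis should give only the E-alkene with the carbinol centre unchanged.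

Step 4
Reactants: 7 (2R,3E)-14-{[tri(propan-2-yl)silyl]oxy}tetradec-3-en-2-ol; 8 oxolane-2-carboxylic acid (racemic)
Product: 9 (2R,3E)-14-{[tri(propan-2-yl)silyl]oxy}tetradec-3-en-2-yl oxolane-2-carboxylate (both C2 epimers)
Conditions: DCC, DMAP (cat.), CH2Cl2, 0 °C → rt
Reagents that add atoms: none
Why: Steglich esterification of a secondary allylic alcohol; O-acylation leaves the carbinol configuration and the E-alkene intact, and the two C2 epimers are carried on together because that centre becomes planar in step 5.

Step 5
Reactants: 9 (2R,3E)-14-{[tri(propan-2-yl)silyl]oxy}tetradec-3-en-2-yl oxolane-2-carboxylate (both C2 epimers)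
Product: 13 (2R)-2-[(2E,4S)-14-{[tri(propan-2-yl)silyl]oxy}tetradec-2-en-4-yl]oxolane-2-carboxylic acid, via lithium enolate 10 (not isolated), via silyl ketene acetal 11 (not isolated), via trimethylsilyl ester 12 (not isolated)
Conditions: LiN(i-Pr)2, THF, −78 °C; Me3SiCl, −78 °C → rt, then 45 °C; MeOH/H2O, aq. citric acid
Reagents that add atoms: none
Why: Ireland–Claisen rearrangement of an α-alkoxy ester in its chelation-controlled form. LiN(i-Pr)2 removes the only acidic C–H (C2–H of the oxolane ester, so both epimers of 9 converge), and lithium bridges the enolate oxygen and ring O1 in a five-membered chelate, so silylation should give ketene acetal 11 with OSiMe3 cis to O1 (Z). The [3,3] shift runs through a chair in which the carbinol methyl is equatorial (an axial methyl would clash 1,3-diaxially with OSiMe3), which fixes the face of the E-alkene that bonds: the new bond forms suprafacially as the C–O bond leaves, trading the (R)-carbinol centre for C1′ and a new E-propenyl group. In that chair O1 is pseudo-equatorial and ring C3 pseudo-axial on the ketene acetal carbon while the tether is pseudo-equatorial on the alkene terminus, which places O1 and the tether syn across the new bond: (2R) at the quaternary carbon and the target arrangement at C1′ (descriptor S in 13 only because propenyl ranks below C2). The step closes no ring; the six-membered array exists only in the transition state. The selectivities needed are ketene acetal geometry (secured by the Li–O1 chelate in THF without donor cosolvent), chair over boat (acyclic E-allyl unit) and equatorial over axial methyl; none depends on an external chiral reagent. Formation of the C=O of silyl ester 12 drives the congested C2–C1′ bond formation irreversibly, and aqueous work-up frees acid 13.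

Step 6
Reactants: 13 (2R)-2-[(2E,4S)-14-{[tri(propan-2-yl)silyl]oxy}tetradec-2-en-4-yl]oxolane-2-carboxylic acid
Product: 15 (2R)-2-[(1R)-1-carboxy-11-{[tri(propan-2-yl)silyl]oxy}undecyl]-5-oxooxolane-2-carboxylic acid, via oxolane diacid 14 (not isolated)
Conditions: RuCl3·xH2O (cat.), NaIO4, EtOAc/MeCN/H2O, rt
Reagents that add atoms: sodium periodate, [Na+].[O-]I(=O)(=O)=O; water, O
Why: RuO4 (octavalent ruthenium, regenerated by periodate) cleaves the propenyl group to the C1′ carboxyl and, more slowly, oxidises the only ether CH2 of the ring (C5, the other α-carbon being quaternary) to the lactone carbonyl, the oxygen analogue of the proline-to-pyroglutamate oxidation; C2 has no hydrogen and C1′–H is deactivated by two carboxyl groups, so both stereocentres should be kept.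

Step 7
Reactants: 15 (2R)-2-[(1R)-1-carboxy-11-{[tri(propan-2-yl)silyl]oxy}undecyl]-5-oxooxolane-2-carboxylic acid
Product: 16 benzyl (2R)-2-[(2R)-1-(benzyloxy)-1-oxo-12-{[tri(propan-2-yl)silyl]oxy}dodecan-2-yl]-5-oxooxolane-2-carboxylate
Conditions: BnBr, KHCO3, Bu4NI (cat.), DMF, rt
Reagents that add atoms: benzyl bromide, BrCc1ccccc1
Why: O-Alkylation of the two carboxylates (SN2 at the benzylic carbon), which is insensitive to hindrance at the acyl carbons; hydrogencarbonate is too weak to enolise C1′ or open the lactone.

Step 8
Reactants: 16 benzyl (2R)-2-[(2R)-1-(benzyloxy)-1-oxo-12-{[tri(propan-2-yl)silyl]oxy}dodecan-2-yl]-5-oxooxolane-2-carboxylate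
Product: 17 benzyl (2R)-2-[(2R)-1-(benzyloxy)-12-hydroxy-1-oxododecan-2-yl]-5-oxooxolane-2-carboxylate
Conditions: HF·pyridine, THF/pyridine, 0 °C → rt
Reagents that add atoms: none
Why: Fluoride-mediated cleavage of the silyl ether under slightly acidic conditions that leave benzyl esters and lactone untouched.

Step 9
Reactants: 18 (2R)-2-hydroxybutanedioic acid [(R)-malic acid]
Product: 19 (3R)-2,5-dioxooxolan-3-yl trifluoroacetate
Conditions: (CF3CO)2O (neat), 0 °C → rt; evaporate
Reagents that add atoms: trifluoroacetic anhydride, O=C(OC(=O)C(F)(F)F)C(F)(F)F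
Why: O-Trifluoroacetylation and dehydrative closure of the five-membered anhydride in one operation under acidic conditions that do not enolise the stereocentre; 19 is used crude.

Step 10
Reactants: 17 benzyl (2R)-2-[(2R)-1-(benzyloxy)-12-hydroxy-1-oxododecan-2-yl]-5-oxooxolane-2-carboxylate; 19 (3R)-2,5-dioxooxolan-3-yl trifluoroacetate
Product: 21 (3R)-4-{[(11R)-12-(benzyloxy)-11-[(2R)-2-[(benzyloxy)carbonyl]-5-oxooxolan-2-yl]-12-oxododecyl]oxy}-3-hydroxy-4-oxobutanoic acid, via trifluoroacetate hemiester 20 (not isolated)
Conditions: THF, rt → 40 °C (no base); then MeOH, rt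
Reagents that add atoms: none
Why: Alcoholysis of an unsymmetrical cyclic anhydride: the primary alcohol should attack the carbonyl next to the trifluoroacetoxy-bearing carbon, the more electrophilic one, giving the 1-ester and freeing the C4 acid; the labile trifluoroacetate of 20 is then removed by methanolysis, and without base no elimination or epimerisation of the malate centre is expected.

Step 11
Reactants: 21 (3R)-4-{[(11R)-12-(benzyloxy)-11-[(2R)-2-[(benzyloxy)carbonyl]-5-oxooxolan-2-yl]-12-oxododecyl]oxy}-3-hydroxy-4-oxobutanoic acid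
Product: 22 (2R)-2-[(1R)-1-carboxy-11-{[(2R)-3-carboxy-2-hydroxypropanoyl]oxy}undecyl]-5-oxooxolane-2-carboxylic acid (CNP0457473.3)
Conditions: H2 (1 atm), 10% Pd/C, EtOAc, rt
Reagents that add atoms: none
Why: Hydrogenolysis of the two benzyl esters under neutral conditions; the malate ester, the free secondary hydroxyl and the lactone are not benzylic, so the target should be released without any hydrolytic step.

## Compound list

1 | 10-bromodecan-1-ol | OCCCCCCCCCCBr | starting material
2 | [(10-bromodecyl)oxy]tri(propan-2-yl)silane | CC(C)[Si](C(C)C)(C(C)C)OCCCCCCCCCCBr | intermediate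
3 | (2R)-but-3-yn-2-ol | C[C@@H](O)C#C | starting material
4 | dilithium (3R)-3-oxidobut-1-yn-1-ide (dilithium alkynolate) | C[C@@H](O[Li])C#C[Li] | intermediate (not isolated)
5 | (2R)-14-{[tri(propan-2-yl)silyl]oxy}tetradec-3-yn-2-ol | C[C@@H](O)C#CCCCCCCCCCCO[Si](C(C)C)(C(C)C)C(C)C | intermediate
6 | sodium (5R)-2,2-bis(2-methoxyethoxy)-5-methyl-3-(10-{[tri(propan-2-yl)silyl]oxy}decyl)-2,5-dihydro-1,2-oxaaluminol-2-uide (cyclic vinylalanate) | C[C@@H]1C=C(CCCCCCCCCCO[Si](C(C)C)(C(C)C)C(C)C)[Al-](OCCOC)(OCCOC)O1.[Na+] | intermediate (not isolated)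
7 | (2R,3E)-14-{[tri(propan-2-yl)silyl]oxy}tetradec-3-en-2-ol | C[C@@H](O)/C=C/CCCCCCCCCCO[Si](C(C)C)(C(C)C)C(C)C | intermediate
8 | oxolane-2-carboxylic acid (racemic) | OC(=O)C1CCCO1 | starting material
9 | (2R,3E)-14-{[tri(propan-2-yl)silyl]oxy}tetradec-3-en-2-yl oxolane-2-carboxylate (both C2 epimers) | O=C(O[C@H](C)/C=C/CCCCCCCCCCO[Si](C(C)C)(C(C)C)C(C)C)C1CCCO1 | intermediate
10 | lithium enolate of 9 (OLi cis to ring oxygen) | [Li]O/C(O[C@H](C)/C=C/CCCCCCCCCCO[Si](C(C)C)(C(C)C)C(C)C)=C1/CCCO1 | intermediate (not isolated)
11 | (Z)-trimethylsilyl ketene acetal of 9 (OSiMe3 cis to ring oxygen) | C[Si](C)(C)O/C(O[C@H](C)/C=C/CCCCCCCCCCO[Si](C(C)C)(C(C)C)C(C)C)=C1/CCCO1 | intermediate (not isolated)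
12 | trimethylsilyl (2R)-2-[(2E,4S)-14-{[tri(propan-2-yl)silyl]oxy}tetradec-2-en-4-yl]oxolane-2-carboxylate | CC(C)[Si](C(C)C)(C(C)C)OCCCCCCCCCC[C@@H](/C=C/C)[C@@]1(C(=O)O[Si](C)(C)C)CCCO1 | intermediate (not isolated)
13 | (2R)-2-[(2E,4S)-14-{[tri(propan-2-yl)silyl]oxy}tetradec-2-en-4-yl]oxolane-2-carboxylic acid | CC(C)[Si](C(C)C)(C(C)C)OCCCCCCCCCC[C@@H](/C=C/C)[C@@]1(C(=O)O)CCCO1 | intermediate
14 | (2R)-2-[(1R)-1-carboxy-11-{[tri(propan-2-yl)silyl]oxy}undecyl]oxolane-2-carboxylic acid | CC(C)[Si](C(C)C)(C(C)C)OCCCCCCCCCC[C@@H](C(=O)O)[C@@]1(C(=O)O)CCCO1 | intermediate (not isolated)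
15 | (2R)-2-[(1R)-1-carboxy-11-{[tri(propan-2-yl)silyl]oxy}undecyl]-5-oxooxolane-2-carboxylic acid | CC(C)[Si](C(C)C)(C(C)C)OCCCCCCCCCC[C@@H](C(=O)O)[C@@]1(C(=O)O)CCC(=O)O1 | intermediate
16 | benzyl (2R)-2-[(2R)-1-(benzyloxy)-1-oxo-12-{[tri(propan-2-yl)silyl]oxy}dodecan-2-yl]-5-oxooxolane-2-carboxylate | CC(C)[Si](C(C)C)(C(C)C)OCCCCCCCCCC[C@@H](C(=O)OCc1ccccc1)[C@@]1(C(=O)OCc2ccccc2)CCC(=O)O1 | intermediate
17 | benzyl (2R)-2-[(2R)-1-(benzyloxy)-12-hydroxy-1-oxododecan-2-yl]-5-oxooxolane-2-carboxylate | OCCCCCCCCCC[C@@H](C(=O)OCc1ccccc1)[C@@]1(C(=O)OCc2ccccc2)CCC(=O)O1 | intermediate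
18 | (2R)-2-hydroxybutanedioic acid [(R)-malic acid] | O=C(O)C[C@@H](O)C(=O)O | starting material
19 | (3R)-2,5-dioxooxolan-3-yl trifluoroacetate | O=C1C[C@@H](OC(=O)C(F)(F)F)C(=O)O1 | intermediate
20 | (3R)-4-{[(11R)-12-(benzyloxy)-11-[(2R)-2-[(benzyloxy)carbonyl]-5-oxooxolan-2-yl]-12-oxododecyl]oxy}-4-oxo-3-[(trifluoroacetyl)oxy]butanoic acid | O=C(O)C[C@@H](OC(=O)C(F)(F)F)C(=O)OCCCCCCCCCC[C@@H](C(=O)OCc1ccccc1)[C@@]1(C(=O)OCc2ccccc2)CCC(=O)O1 | intermediate (not isolated)
21 | (3R)-4-{[(11R)-12-(benzyloxy)-11-[(2R)-2-[(benzyloxy)carbonyl]-5-oxooxolan-2-yl]-12-oxododecyl]oxy}-3-hydroxy-4-oxobutanoic acid | O=C(O)C[C@@H](O)C(=O)OCCCCCCCCCC[C@@H](C(=O)OCc1ccccc1)[C@@]1(C(=O)OCc2ccccc2)CCC(=O)O1 | intermediate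
22 | (2R)-2-[(1R)-1-carboxy-11-{[(2R)-3-carboxy-2-hydroxypropanoyl]oxy}undecyl]-5-oxooxolane-2-carboxylic acid | O=C(O)C[C@@H](O)C(=O)OCCCCCCCCCC[C@@H](C(=O)O)[C@@]1(C(=O)O)CCC(=O)O1 | target

## Step count and least certain steps

Total: 11 steps. Longest linear sequence: 10 steps (steps 1–8, 10, 11 from 1); step 9 is a one-step side branch.

Step 5 (key step). The most likely failure is incomplete control of ketene acetal geometry: if the lithium chelate to the ring oxygen of the cyclic α-alkoxy ester is only partly formed, both geometries are silylated and the configuration at C2 erodes, while C1′ stays secure. A slow shift of the tetrasubstituted ketene acetal could also let fragmentation to a ketene compete. The fallback sets out from 7 and returns at 15, using an acyclic α-benzyloxy ester, for which chelation-controlled enolisation is well documented, and carrying the C5 carbonyl as a terminal alkene: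
- Commercial (benzyloxy)acetic acid is alkylated as its dianion (LiN(i-Pr)2, THF/DMPU) with 4-bromobut-1-ene to give racemic 2-(benzyloxy)hex-5-enoic acid F1.
- Steglich esterification with 7 gives (2R,3E)-14-{[tri(propan-2-yl)silyl]oxy}tetradec-3-en-2-yl 2-(benzyloxy)hex-5-enoate F2.
- Ireland–Claisen rearrangement of F2 (LiN(i-Pr)2, Me3SiCl; lithium chelate to the benzyl ether oxygen) should give (2R,3S)-2-(benzyloxy)-2-(but-3-en-1-yl)-3-[(1E)-prop-1-en-1-yl]-13-{[tri(propan-2-yl)silyl]oxy}tridecanoic acid F3.
- Ozonolysis of both alkenes (O3, CH2Cl2/MeOH, −78 °C; Me2S) and Pinnick oxidation (NaClO2, NaH2PO4, 2-methylbut-2-ene) give (3R,4R)-3-(benzyloxy)-14-{[tri(propan-2-yl)silyl]oxy}tetradecane-1,3,4-tricarboxylic acid F4.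
- Hydrogenolysis (H2, 10% Pd/C) gives (3R,4R)-3-hydroxy-14-{[tri(propan-2-yl)silyl]oxy}tetradecane-1,3,4-tricarboxylic acid F5, which closes to the γ-lactone 15 with catalytic TsOH in CH2Cl2.

Step 6. The most likely failure is over-oxidation at the O–CH2 of the silyl ether during the long exposure needed for the ether C–H oxidation, or stalling at 14 because the carboxyl on C2 makes the ring oxygen electron-poor. Partial epimerisation at C1′ through the transient aldehyde is a lesser concern. The fallback abandons C–H oxidation altogether: it is the detour already described for step 5, setting out from 7 and returning at 15, in which the C5 carbonyl arises by ozonolysis of a terminal alkene. It makes no further compound.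

Step 10. The most likely failure is attack at the wrong anhydride carbonyl, giving the 4-ester regioisomer, or loss of trifluoroacetic acid by elimination to a maleate if the mixture becomes basic. The fallback sets out from 17 and returns at 22, forming the ester at the alkyl carbon instead:
- I2, PPh3 and imidazole convert 17 into benzyl (2R)-2-[(2R)-1-(benzyloxy)-12-iodo-1-oxododecan-2-yl]-5-oxooxolane-2-carboxylate F6.
- Commercial D-aspartic acid 4-benzyl ester is diazotised (NaNO2, aq. H2SO4, retention through the α-lactone) to (2R)-4-(benzyloxy)-2-hydroxy-4-oxobutanoic acid F7.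
- The caesium carboxylate of F7 (Cs2CO3, DMF) displaces iodide from F6 to give benzyl (2R)-2-[(2R)-1-(benzyloxy)-12-{[(2R)-4-(benzyloxy)-2-hydroxy-4-oxobutanoyl]oxy}-1-oxododecan-2-yl]-5-oxooxolane-2-carboxylate F8.
- Hydrogenolysis of the three benzyl esters (H2, 10% Pd/C) gives 22.

Step 2. The most likely failure is E2 elimination of the primary bromide by the basic dianion, or sluggish alkylation with some O-alkylation in the donor cosolvent. The fallback sets out from 2 and returns at 5, forming the carbinol centre by catalysis:
- LiC≡CH·H2NCH2CH2NH2 in DMSO converts 2 into (dodec-11-yn-1-yloxy)tri(propan-2-yl)silane F9.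
- n-BuLi and N-methoxy-N-methylacetamide give 14-{[tri(propan-2-yl)silyl]oxy}tetradec-3-yn-2-one F10.
- Noyori-type asymmetric transfer hydrogenation with RuCl[(R,R)-TsDPEN](p-cymene) in i-PrOH should give 5.

## Further compounds

F1 | step 5 | 2-(benzyloxy)hex-5-enoic acid (racemic) | C=CCCC(OCc1ccccc1)C(=O)O
F2 | step 5 | (2R,3E)-14-{[tri(propan-2-yl)silyl]oxy}tetradec-3-en-2-yl 2-(benzyloxy)hex-5-enoate | C=CCCC(OCc1ccccc1)C(=O)O[C@H](C)/C=C/CCCCCCCCCCO[Si](C(C)C)(C(C)C)C(C)C
F3 | step 5 | (2R,3S)-2-(benzyloxy)-2-(but-3-en-1-yl)-3-[(1E)-prop-1-en-1-yl]-13-{[tri(propan-2-yl)silyl]oxy}tridecanoic acid | CC(C)[Si](C(C)C)(C(C)C)OCCCCCCCCCC[C@@H](/C=C/C)[C@@](OCc1ccccc1)(C(=O)O)CCC=C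
F4 | step 5 | (3R,4R)-3-(benzyloxy)-14-{[tri(propan-2-yl)silyl]oxy}tetradecane-1,3,4-tricarboxylic acid | CC(C)[Si](C(C)C)(C(C)C)OCCCCCCCCCC[C@@H](C(=O)O)[C@@](OCc1ccccc1)(C(=O)O)CCC(=O)O
F5 | step 5 | (3R,4R)-3-hydroxy-14-{[tri(propan-2-yl)silyl]oxy}tetradecane-1,3,4-tricarboxylic acid | CC(C)[Si](C(C)C)(C(C)C)OCCCCCCCCCC[C@@H](C(=O)O)[C@@](O)(C(=O)O)CCC(=O)O
F0 | step 6 | none | none
F6 | step 10 | benzyl (2R)-2-[(2R)-1-(benzyloxy)-12-iodo-1-oxododecan-2-yl]-5-oxooxolane-2-carboxylate | ICCCCCCCCCC[C@@H](C(=O)OCc1ccccc1)[C@@]1(C(=O)OCc2ccccc2)CCC(=O)O1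
F7 | step 10 | (2R)-4-(benzyloxy)-2-hydroxy-4-oxobutanoic acid | O=C(OCc1ccccc1)C[C@@H](O)C(=O)O
F8 | step 10 | benzyl (2R)-2-[(2R)-1-(benzyloxy)-12-{[(2R)-4-(benzyloxy)-2-hydroxy-4-oxobutanoyl]oxy}-1-oxododecan-2-yl]-5-oxooxolane-2-carboxylate | O=C(OCc1ccccc1)C[C@@H](O)C(=O)OCCCCCCCCCC[C@@H](C(=O)OCc1ccccc1)[C@@]1(C(=O)OCc2ccccc2)CCC(=O)O1
F9 | step 2 | (dodec-11-yn-1-yloxy)tri(propan-2-yl)silane | C#CCCCCCCCCCCO[Si](C(C)C)(C(C)C)C(C)C
F10 | step 2 | 14-{[tri(propan-2-yl)silyl]oxy}tetradec-3-yn-2-one | CC(=O)C#CCCCCCCCCCCO[Si](C(C)C)(C(C)C)C(C)C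
A1 | alternative 1 | 4-benzyl-3-(12-{[tri(propan-2-yl)silyl]oxy}dodecanoyl)-1,3-oxazolidin-2-one (auxiliary drawn without its configuration here and in A3) | CC(C)[Si](C(C)C)(C(C)C)OCCCCCCCCCCCC(=O)N1C(Cc2ccccc2)COC1=O
A2 | alternative 1 | dibenzyl 2-oxopentanedioate | O=C(CCC(=O)OCc1ccccc1)C(=O)OCc1ccccc1
A3 | alternative 1 | dibenzyl (2R)-2-hydroxy-2-[(2R)-1-(4-benzyl-2-oxo-1,3-oxazolidin-3-yl)-1-oxo-12-{[tri(propan-2-yl)silyl]oxy}dodecan-2-yl]pentanedioate | CC(C)[Si](C(C)C)(C(C)C)OCCCCCCCCCC[C@@H](C(=O)N1C(Cc2ccccc2)COC1=O)[C@@](O)(C(=O)OCc1ccccc1)CCC(=O)OCc1ccccc1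
A4 | alternative 2 | methyl 5-{[tri(propan-2-yl)silyl]oxy}furan-2-carboxylate | COC(=O)c1ccc(O[Si](C(C)C)(C(C)C)C(C)C)o1
A5 | alternative 2 | tert-butyl (2E)-4-oxobut-2-enoate | O=C/C=C/C(=O)OC(C)(C)C
A6 | alternative 2 | methyl (2R)-2-[(2R)-1-tert-butoxy-1,4-dioxobutan-2-yl]-5-oxo-2,5-dihydrofuran-2-carboxylate | O=CC[C@@H](C(=O)OC(C)(C)C)[C@@]1(C(=O)OC)C=CC(=O)O1
A7 | alternative 3 | 12-{[tri(propan-2-yl)silyl]oxy}dodec-1-en-1-one (alkylketene) | O=C=CCCCCCCCCCCO[Si](C(C)C)(C(C)C)C(C)C
A8 | alternative 3 | benzyl (2R,3R)-2-[3-(benzyloxy)-3-oxopropyl]-4-oxo-3-(10-{[tri(propan-2-yl)silyl]oxy}decyl)oxetane-2-carboxylate | CC(C)[Si](C(C)C)(C(C)C)OCCCCCCCCCC[C@H]1C(=O)O[C@]1(C(=O)OCc1ccccc1)CCC(=O)OCc1ccccc1
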